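## Structural features

The target is a diaryl ether: two benzene rings joined through one oxygen, C6–O–C1' (unprimed atoms are ring A, primed atoms ring B). Ring A is pentasubstituted, with C1 OMe, C2 Br, C3 H, C4 Br, C5 Br and C6 O-aryl. Ring B is a 2,4-dibromophenol whose second ortho position carries the ether oxygen: C1' ether O, C3' Br, C5' Br, C6' OH, with hydrogen at C2' and C4'. There is no stereocentre, and the ether axis is not expected to give separable atropisomers, so configuration is not an issue. The fragile elements are the five aryl C–Br bonds (which exclude hydrogenolysis and long exposure to alkyllithiums or low-valent metals), the acidic ring B phenol, which must be kept distinct from the ring A oxygen that ends up methylated, and the crowded methyl ether, which must survive the last deprotection. The real difficulty is ring A. C2 and C4 are ortho and para to the C1 oxygen and can be reached by electrophilic bromination, but C5 is meta to C1–O, and the C6 oxygen that could direct to it would direct just as well to its para position C3, which must stay free. The key step exploits the contiguous array C2(Br)–C1(O)–C6(O)–C5(Br): the dioxygenated pair C1–C6 is delivered as the C=C of a ketene acetal and is set between the two bromine-bearing α-carbons of a symmetric 2,5-dibromothiophene 1,1-dioxide. The inner carbons of the diene become C3–H and C4–H, and C4 is then the only open position para to the liberated C1 hydroxyl.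

## Logic of the disconnections

**20 to 19.** The O–CH2Ph bond on the C6' oxygen is cut. The ring B hydroxyl has to be masked while the ring A oxygen is methylated, and a benzyl ether is inert to carbonate bases, amide bases, peracid and electrophilic bromine. Nothing is gained in skeleton; the gain is that the two phenolic oxygens stay distinguishable. The forward step must cleave this ether without touching five C–Br bonds or the methyl ether, which calls for a non-reductive Lewis acid method with a cation scavenger.

**19 to 18.** The O–CH3 bond at C1 is cut, because the stage before needs the C1 hydroxyl free as a directing group. The forward step is the O-alkylation of a hindered, acidic phenol that is the only free hydroxyl in the molecule.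

**18 to 17.** The C4–Br bond is cut. C4 is para to the C1 hydroxyl and is the only ortho or para position still bearing hydrogen, so this bromine can be left to ordinary electrophilic substitution. The ring-forming step then has to deliver only the two bromines that flank the oxygens, which keeps the diene symmetric. The forward step must stop at monobromination and must not touch ring B, which is twice brominated and has no free hydroxyl.

**17 to 3 and 13 (through 16, 15 and 14).** The bonds C1–C2 and C5–C6 are cut, after the O–Si bond, one silanol and SO2 are formally restored. These two bonds flank the dioxygenated pair, so cutting them divides ring A into a symmetric four-carbon unit carrying both bromines and a two-carbon unit carrying both oxygens and the whole of ring B. Ring A disappears altogether, the C5 bromine is fixed by construction, and the ether bond C6–O is never formed at an aromatic carbon. The forward step must have cycloaddition outrun self-reaction of 3 and must aromatise by loss of a silyloxy group and not of the aryloxy group. For the first demand the silyl groups are kept small (trimethylsilyl), since the acetal carbon has to bond to a fully substituted carbon.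

**13 to 11 (through 12).** Two O–Si bonds are cut, giving the free carboxylic acid. The forward step is an enolisation with a hindered amide base at low temperature, with the silyl chloride present, so that the aryl bromides are not attacked.

**11 to 8 and 9 (through 10).** The O–CH2 bond at the C1' oxygen is cut. The oxygen that will later join the two rings is introduced as a phenoxide nucleophile, and ring B is reduced to a mono-protected bromocatechol. The forward step is a plain phenoxide alkylation followed by ester hydrolysis.

**8 to 6 (through 7), and 6 to 4 and 5.** The C1'–O bond is traced back to a C1'–CHO bond, and the benzyl ether to the free phenol. In 4 both bromines already stand ortho and para to the hydroxyl, so the regiochemistry of ring B comes with the starting material. The forward step must exchange the formyl carbon for oxygen with aryl migration and not hydride migration, which the ortho alkoxy group should favour.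

**3 to 1 (through 2).** The two S=O bonds are cut. The forward step needs a strongly electrophilic oxidant, because the thiophene is electron-poor, and it must carry the intermediate S-oxide on quickly.

## Other disconnections considered

**Alternative 1:** The cut lies in ring B, at the ether bond C1'–O and at the C6'–O bond, the latter traced back to a C6'–I bond. Ring B then comes from 3,5-dibromobenzyne A4, released by a fluoride source from the silylaryl triflate A3, and ring A from the complete phenol A2. In the forward key step the phenoxide of A2 would add to the aryne carbon remote from the flanking bromine (C1'), and the aryl anion left at C6' would be intercepted by an iodine donor of the perfluoroalkyl iodide type, giving the iodo ether A1. A selective exchange of iodine for oxygen, for instance iodine–magnesium exchange, borylation and oxidation, would then lead to the target.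

- In its favour: the plan is convergent, closes no ring and runs under nearly neutral conditions. The orientation of the addition is controlled by the inductive pull of the adjacent bromine on the aryne, which is the equal of the symmetry argument of the chosen plan. The methyl ether is present from the start, so no benzyl group and no late methylation are needed; on protecting-group economy the alternative is the better.
- Against it here: A2 already contains the whole ring A pattern, with bromine at C5 and hydrogen at C3. The hardest part of the problem is thereby moved into a building block that no direct bromination supplies, since its only free position is para to its own hydroxyl. The anion at C6' sits next to the C5' bromine and could expel bromide to form a second aryne before it meets the iodine donor. A2 is a hindered, weakly nucleophilic phenoxide. The final exchange must pick one C–I bond out from five C–Br bonds.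
- Comparison: on structure, the alternative joins two finished rings, whereas the chosen plan creates ring A and its bromine pattern in one step. On mechanism, it depends on trapping a short-lived aryl anion in competition with β-elimination, whereas the chosen plan depends on a pericyclic sequence whose only open question is rate. On step economy, the aryne sequence itself is short (about three steps from A2 and A3), but the syntheses of A2 and A3 would make the total at least as long as the nine steps of the chosen plan.

**Alternative 2:** Here ring B is taken apart. The bromine-bearing carbon C5' is removed as a one-carbon unit (bonds C5'–C6' and C5'–C4'), which leaves the cyclopentadiene A6, with a silyloxy group on the future C6' and the finished ring A aryloxy group on the future C1'. In the forward key step dibromocarbene A7, generated from the haloform and a tert-alkoxide, would add to the silyl enol ether double bond of A6. The gem-dibromocyclopropane would open with loss of bromide and of the silyl group, expanding the ring to the bromophenol A5. Bromination para to the C6' hydroxyl, at C3', would complete the target.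

- In its favour: the C5' bromine arrives with the carbene, so its position is fixed by construction in the same way as C2 and C5 in the chosen plan; on this point the two are equal. The ring B hydroxyl emerges free and directs the last bromination, so no protecting group is needed on ring B; here the alternative is the better.
- Against it here: the construction is spent on ring B, whose substitution pattern is available from commerce, while ring A with its C5 bromine must be complete before A6 can be made. A6 would have to be built from A2, so the difficulty noted under Alternative 1 returns. A6 is a doubly oxygenated cyclopentadiene, liable to 1,5-hydrogen shifts, which would change the double bond that is cyclopropanated, and to Diels–Alder dimerisation. The carbene has two electron-rich double bonds to choose from, and the conditions are strongly basic.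
- Comparison: on structure, the alternative builds the easy ring and the chosen plan the difficult one. On mechanism, a carbene addition with electrocyclic opening on a labile diene stands against a cycloaddition with extrusion on a diene that can be crystallised and stored. On step economy, the two steps after A6 are fewer than the three after 17, but the preparation of A2 and its elaboration to A6 would outweigh this.

**Alternative 3:** Ring A is traced back to a non-aromatic six-membered ring. The C2–Br and C4–Br bonds and the aromatic unsaturation are removed, which leads to the bromo enone A9. Its vinylic bromine is the future C5–Br and its aryloxy group the future C6 substituent. A9 would come from the aryloxy dione A11 by conversion of one carbonyl into the vinylogous acid bromide, and A11 from cyclohexane-1,3-dione A10 and phenol 8. In the forward key step three equivalents of the halogen would brominate A9 at the α' carbon, hydrogen bromide would be lost, the dienone would tautomerise to the phenol, and the new phenol would be brominated ortho and para. The product A8 is the same substance as 18 of the chosen route.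

- In its favour: the carbocyclic starting material is cheap, the C5 bromine is placed by carbonyl chemistry, and one reagent performs the dehydrogenation and both ring brominations. No moisture-sensitive ketene acetal, no thiophene dioxide and no cryogenic step are needed. The plan would reach 18 in about six operations against the seven of the chosen plan, so on step economy and ease of operation it is the equal or the better.
- Against it here: the O-arylation of C2 of A10 by the hindered, acidic phenol 8, whether by carbenoid O–H insertion of a diazo derivative of A10 or by substitution on a 2-halo derivative, is a weak link. The brominative aromatisation passes through non-aromatic bromo ketones, where the site of attack is set by enolisation and not by aromatic directing effects, so bromine could also enter at the carbon that becomes C3. The several equivalents of hydrogen bromide set free would endanger the benzyl ether and the vinylogous acyl bromide.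
- Comparison: on structure, both plans make ring A from a non-aromatic precursor and both place the C5 bromine by construction. The chosen plan also fixes the C2 bromine by construction and leaves a single, fully directed aromatic bromination, whereas the alternative must control three halogenation events in one flask. On mechanism, ionic enol brominations and eliminations stand against a pericyclic sequence. The chosen plan is preferred because secure placement of every substituent is judged to outweigh one step.

Key step: step 6

Remark on the chemistry (assumption): the silyl groups of the ketene acetal are taken as trimethylsilyl, because the acetal carbon must bond to a fully substituted C(Br)(SO2) carbon and because the labile aryl trimethylsilyl ether is cleaved in the work-up of the cycloaddition, which saves a separate desilylation; the ring B hydroxyl is carried as its benzyl ether.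

## Route

Step 1
Reactants: 1 2,5-dibromothiophene
Product: 3 2,5-dibromothiophene 1,1-dioxide, via 2,5-dibromothiophene 1-oxide 2 (not isolated)
Conditions: H2O2·urea, (CF3CO)2O, MeCN/CH2Cl2, 0 °C → rt
Reagents that add atoms: trifluoroperacetic acid, OOC(=O)C(F)(F)F, made in the flask from hydrogen peroxide–urea, OO.NC(N)=O, and trifluoroacetic anhydride, O=C(OC(=O)C(F)(F)F)C(F)(F)F
Why: Electrophilic S-oxidation of an electron-poor thiophene needs the strongest common peracid; trifluoroperacetic acid should oxidise the sulfide to the S-oxide 2 and then, faster, to the sulfone, so that the dimerisation-prone S-oxide does not build up, and the two α-bromines should slow the self-dimerisation of 3 enough for isolation by crystallisation.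

Step 2
Reactants: 4 3,5-dibromosalicylaldehyde (3,5-dibromo-2-hydroxybenzaldehyde); 5 benzyl bromide
Product: 6 2-(benzyloxy)-3,5-dibromobenzaldehyde
Conditions: K2CO3, DMF, rt
Reagents that add atoms: none
Why: Williamson ether synthesis; the phenol, acidified by the ortho formyl group and two bromines, is fully deprotonated by K2CO3, and benzyl bromide is an unhindered SN2 electrophile, so the crowded oxygen should still be alkylated cleanly.

Step 3
Reactants: 6 2-(benzyloxy)-3,5-dibromobenzaldehyde
Product: 8 2-(benzyloxy)-3,5-dibromophenol, via aryl formate 7 (not isolated)
Conditions: mCPBA, CH2Cl2, rt → 40 °C; NaHCO3 wash; then K2CO3 (cat.), MeOH, rt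
Reagents that add atoms: mCPBA (3-chloroperbenzoic acid), OOC(=O)c1cccc(Cl)c1
Why: Baeyer–Villiger oxidation of the Dakin type; the Criegee adduct of an ortho-alkoxybenzaldehyde should rearrange with aryl migration to the formate 7, which is methanolysed to the phenol, while the benzyl ether and the aryl bromides are inert to peracid.

Step 4
Reactants: 8 2-(benzyloxy)-3,5-dibromophenol; 9 methyl bromoacetate
Product: 11 [2-(benzyloxy)-3,5-dibromophenoxy]acetic acid, via methyl ester 10 (not isolated)
Conditions: K2CO3, DMF, rt; then LiOH, H2O/THF, rt; HCl
Reagents that add atoms: lithium hydroxide, [Li+].[OH-] (supplies the carboxyl OH oxygen)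
Why: Williamson O-alkylation of the phenoxide by an α-halo ester (SN2), followed by saponification in the same flask; neither stage affects the benzyl ether or the aryl bromides, and acidification should precipitate the acid.

Step 5
Reactants: 11 [2-(benzyloxy)-3,5-dibromophenoxy]acetic acid
Product: 13 1,1-bis(trimethylsilyloxy)-2-[2-(benzyloxy)-3,5-dibromophenoxy]ethene, via trimethylsilyl ester 12 (not isolated)
Conditions: Me3SiCl, Et3N, THF, 0 °C → rt; then LiN(SiMe3)2, Me3SiCl, THF, −78 → 0 °C; hexane, filtration under Ar, used crude
Reagents that add atoms: chlorotrimethylsilane, C[Si](C)(C)Cl
Why: Silyl ester formation followed by silyl ketene acetal formation: LiN(SiMe3)2 deprotonates the α-aryloxy silyl ester at −78 °C with the silyl chloride present, so the enolate is trapped on oxygen as it forms and the aryl bromides are not attacked; the two silyloxy groups are identical, so no double-bond isomers arise.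

Step 6
Reactants: 3 2,5-dibromothiophene 1,1-dioxide; 13 1,1-bis(trimethylsilyloxy)-2-[2-(benzyloxy)-3,5-dibromophenoxy]ethene
Product: 17 2-[2-(benzyloxy)-3,5-dibromophenoxy]-3,6-dibromophenol, via bridged sulfone cycloadduct 14 (not isolated), via bis(trimethylsilyloxy)cyclohexadiene 15 (not isolated), via aryl trimethylsilyl ether 16 (not isolated)
Conditions: PhMe, 3 added slowly to 13 (1.3 equiv), rt → 80 °C; then 1 M HCl, THF/MeOH, rt
Reagents that add atoms: none
Why: The electron-poor, non-aromatic diene 3 and the electron-rich ketene acetal 13 should combine in an inverse-electron-demand [4+2] cycloaddition, probably asynchronous, in which the nucleophilic CH(OAr) carbon bonds to one brominated α-carbon of 3 (C5–C6) and the acetal carbon closes onto the other (C1–C2), giving the bridged sulfone 14. Cheletropic loss of SO2 from 14 gives the cyclohexadiene 15, in which C6 carries hydrogen and the aryloxy group while C1 carries two silyloxy groups and no hydrogen, so the only aromatising 1,2-elimination is loss of trimethylsilanol (ionisation of the silyl ketal, then loss of the C6 proton) to the aryl silyl ether 16, with the aryloxy group retained. The acidic methanolic work-up cleaves the labile O–SiMe3 bond of 16 and would hydrolyse any surviving 15 to the cyclohexa-2,4-dienone tautomer of 17, so both paths converge on the phenol 17. The closest known reaction types are the cycloadditions of halogenated thiophene 1,1-dioxides with alkenes, which lose SO2 spontaneously, and the aromatisation of ketene acetal adducts of electron-poor dienes such as 2-pyrones and 1,2,4-triazines by loss of an oxygen group. Ring A is closed as a six-membered carbocycle by an intermolecular [4+2] annulation that forms two C–C bonds, the sulfur ring serving as a template that is excised. No stereocentre survives, since the stereogenic carbons of 14 and 15 are erased on aromatisation, so endo or exo approach is immaterial. Orientation is not an issue because 3 is C2v-symmetric; the selectivity needed is cross-cycloaddition over self-dimerisation of 3, which the two α-bromines, the slow addition of 3 to an excess of the far more nucleophilic 13 and the small trimethylsilyl groups should secure, while the apolar medium without Lewis acid disfavours a stepwise addition–elimination at the C–Br carbons.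

Step 7
Reactants: 17 2-[2-(benzyloxy)-3,5-dibromophenoxy]-3,6-dibromophenol
Product: 18 2-[2-(benzyloxy)-3,5-dibromophenoxy]-3,4,6-tribromophenol
Conditions: NBS (1.05 equiv), MeCN, 0 °C → rt, dark
Reagents that add atoms: N-bromosuccinimide, O=C1CCC(=O)N1Br
Why: Electrophilic aromatic bromination; C4 is the only position ortho or para to the free hydroxyl that still carries hydrogen, C3 is meta to it, and ring B is deactivated by two bromines and has no free phenol, so one equivalent of NBS should brominate C4 only.

Step 8
Reactants: 18 2-[2-(benzyloxy)-3,5-dibromophenoxy]-3,4,6-tribromophenol
Product: 19 2-(benzyloxy)-1,5-dibromo-3-(2,3,5-tribromo-6-methoxyphenoxy)benzene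
Conditions: MeI, K2CO3, DMF, rt
Reagents that add atoms: iodomethane, CI
Why: Williamson methylation of an acidic polybromophenoxide with an unhindered electrophile; the benzyl ether keeps the ring B oxygen out of the reaction, so only the C1 oxygen is methylated.

Step 9
Reactants: 19 2-(benzyloxy)-1,5-dibromo-3-(2,3,5-tribromo-6-methoxyphenoxy)benzene
Product: 20 2,4-dibromo-6-(2,3,5-tribromo-6-methoxyphenoxy)phenol (target)
Conditions: BCl3, C6HMe5, CH2Cl2, −78 °C; MeOH
Reagents that add atoms: none
Why: Lewis acid debenzylation with a cation scavenger; BCl3 activates the benzylic C–O bond and pentamethylbenzene captures the benzyl cation by Friedel–Crafts alkylation, so at −78 °C the methyl ether and the five C–Br bonds should remain intact and the reductive conditions that would remove bromine are avoided.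

## Compound list

1 | 2,5-dibromothiophene | Brc1ccc(Br)s1 | starting material
2 | 2,5-dibromothiophene 1-oxide | O=S1C(Br)=CC=C1Br | intermediate
3 | 2,5-dibromothiophene 1,1-dioxide | O=S1(=O)C(Br)=CC=C1Br | intermediate
4 | 3,5-dibromosalicylaldehyde (3,5-dibromo-2-hydroxybenzaldehyde) | O=Cc1cc(Br)cc(Br)c1O | starting material
5 | benzyl bromide | BrCc1ccccc1 | starting material
6 | 2-(benzyloxy)-3,5-dibromobenzaldehyde | O=Cc1cc(Br)cc(Br)c1OCc1ccccc1 | intermediate
7 | 2-(benzyloxy)-3,5-dibromophenyl formate | O=COc1cc(Br)cc(Br)c1OCc1ccccc1 | intermediate
8 | 2-(benzyloxy)-3,5-dibromophenol | Oc1cc(Br)cc(Br)c1OCc1ccccc1 | intermediate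
9 | methyl bromoacetate | COC(=O)CBr | starting material
10 | methyl [2-(benzyloxy)-3,5-dibromophenoxy]acetate | COC(=O)COc1cc(Br)cc(Br)c1OCc1ccccc1 | intermediate
11 | [2-(benzyloxy)-3,5-dibromophenoxy]acetic acid | OC(=O)COc1cc(Br)cc(Br)c1OCc1ccccc1 | intermediate
12 | trimethylsilyl [2-(benzyloxy)-3,5-dibromophenoxy]acetate | C[Si](C)(C)OC(=O)COc1cc(Br)cc(Br)c1OCc1ccccc1 | intermediate
13 | 1,1-bis(trimethylsilyloxy)-2-[2-(benzyloxy)-3,5-dibromophenoxy]ethene | C[Si](C)(C)OC(O[Si](C)(C)C)=COc1cc(Br)cc(Br)c1OCc1ccccc1 | intermediate
14 | 6-[2-(benzyloxy)-3,5-dibromophenoxy]-1,4-dibromo-5,5-bis(trimethylsilyloxy)-7-thiabicyclo[2.2.1]hept-2-ene 7,7-dioxide (racemic; configuration at C6 undefined and lost later) | O=S1(=O)C2(Br)C=CC1(Br)C(O[Si](C)(C)C)(O[Si](C)(C)C)C2Oc1cc(Br)cc(Br)c1OCc1ccccc1 | intermediate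
15 | 6-[2-(benzyloxy)-3,5-dibromophenoxy]-1,4-dibromo-5,5-bis(trimethylsilyloxy)cyclohexa-1,3-diene (racemic) | BrC1=CC=C(Br)C(O[Si](C)(C)C)(O[Si](C)(C)C)C1Oc1cc(Br)cc(Br)c1OCc1ccccc1 | intermediate
16 | {2-[2-(benzyloxy)-3,5-dibromophenoxy]-3,6-dibromophenoxy}trimethylsilane | C[Si](C)(C)Oc1c(Br)ccc(Br)c1Oc1cc(Br)cc(Br)c1OCc1ccccc1 | intermediate
17 | 2-[2-(benzyloxy)-3,5-dibromophenoxy]-3,6-dibromophenol | Oc1c(Br)ccc(Br)c1Oc1cc(Br)cc(Br)c1OCc1ccccc1 | intermediate
18 | 2-[2-(benzyloxy)-3,5-dibromophenoxy]-3,4,6-tribromophenol | Oc1c(Br)cc(Br)c(Br)c1Oc1cc(Br)cc(Br)c1OCc1ccccc1 | intermediate
19 | 2-(benzyloxy)-1,5-dibromo-3-(2,3,5-tribromo-6-methoxyphenoxy)benzene | COc1c(Br)cc(Br)c(Br)c1Oc1cc(Br)cc(Br)c1OCc1ccccc1 | intermediate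
20 | 2,4-dibromo-6-(2,3,5-tribromo-6-methoxyphenoxy)phenol | COc1c(Br)cc(Br)c(Br)c1Oc1cc(Br)cc(Br)c1O | target

## Step count and least certain steps

Total step count: 9 steps. Longest linear sequence: 8 steps (steps 2 to 9, from 4); the branch from 1 is one step (step 1).

**Step 6 (key step).** Three processes are most likely to interfere. The first is a stepwise polar addition of the ketene acetal to the vinyl sulfone followed by loss of bromide, which would give substitution in place of annulation. The second is self-dimerisation of the diene outrunning the cycloaddition, because both new bonds are made at fully substituted carbons. The third is hydrolytic loss of the ketene acetal before it reacts.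

Fallback: the route is left at 8 and rejoined at 17, with ring A bought as a preformed arene. The phenoxide of 8 (K2CO3, DMF, 80 °C) would displace the fluoride, activated by the ortho formyl group, of 3,6-dibromo-2-fluorobenzaldehyde (O=Cc1c(F)c(Br)ccc1Br, a catalogue compound) in a nucleophilic aromatic substitution. This would give 2-[2-(benzyloxy)-3,5-dibromophenoxy]-3,6-dibromobenzaldehyde F1. Baeyer–Villiger oxidation with mCPBA would convert it into 2-[2-(benzyloxy)-3,5-dibromophenoxy]-3,6-dibromophenyl formate F2, and methanolysis (K2CO3 cat., MeOH) would give 17.

**Step 1.** The oxidation may stall at the S-oxide, which dimerises by cycloaddition, or the product may be consumed by further oxidation of its double bonds; either process lowers the supply of 3.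

Fallback: the route is left at 1 and rejoined at 3, with the oxidation carried out on an electron-rich, sterically shielded thiophene. Double bromine–lithium exchange on 1 (BuLi, THF, −78 °C) and silylation with Me3SiCl would give 2,5-bis(trimethylsilyl)thiophene F3. mCPBA in CH2Cl2 would oxidise it smoothly to 2,5-bis(trimethylsilyl)thiophene 1,1-dioxide F4. Ipso bromodesilylation with Br2 and AgBF4 in CH2Cl2 would then give 3.

**Step 3.** Hydride migration in the Criegee adduct may compete with aryl migration and lead to the benzoic acid. The ortho benzyloxy group is pushed out of conjugation by its two neighbours, and the ring is electron-poor.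

Fallback: the route is left at 4 and rejoined at 8, with the rearrangement driven by a phenoxide and not by an ether oxygen. Dakin oxidation of 4 (H2O2, NaOH, H2O/THF, 0 °C → rt) would give 3,5-dibromobenzene-1,2-diol F5. One equivalent of 5 with NaHCO3 in DMF at 40 °C would then benzylate the monoanion at the more acidic hydroxyl, the one ortho and para to the bromines, which is the oxygen that carries the benzyl group in 8.

**Step 9.** Two processes may interfere: cleavage of the crowded ring A methyl ether alongside the benzyl ether, and transfer of the benzyl cation to an aromatic carbon of the product.

Fallback: the route is left at 19 and rejoined at 20. The Lewis acid is replaced by a Brønsted acid "push–pull" cleavage (CF3CO2H, PhSMe, rt), in which the protonated ether hands its benzyl group to sulfur in an SN2 process. A methyl ether is not cleaved in this way under these conditions, and no new compound is formed on the way.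

## Further compounds

F1 | step 6 | 2-[2-(benzyloxy)-3,5-dibromophenoxy]-3,6-dibromobenzaldehyde | O=Cc1c(Br)ccc(Br)c1Oc1cc(Br)cc(Br)c1OCc1ccccc1
F2 | step 6 | 2-[2-(benzyloxy)-3,5-dibromophenoxy]-3,6-dibromophenyl formate | O=COc1c(Br)ccc(Br)c1Oc1cc(Br)cc(Br)c1OCc1ccccc1
F3 | step 1 | 2,5-bis(trimethylsilyl)thiophene | C[Si](C)(C)c1ccc([Si](C)(C)C)s1
F4 | step 1 | 2,5-bis(trimethylsilyl)thiophene 1,1-dioxide | C[Si](C)(C)C1=CC=C([Si](C)(C)C)S1(=O)=O
F5 | step 3 | 3,5-dibromobenzene-1,2-diol | Oc1cc(Br)cc(Br)c1O
F0 | step 9 | none | none
A1 | alternative 1 | 1,2,5-tribromo-3-(3,5-dibromo-2-iodophenoxy)-4-methoxybenzene | COc1c(Br)cc(Br)c(Br)c1Oc1cc(Br)cc(Br)c1I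
A2 | alternative 1 | 2,3,5-tribromo-6-methoxyphenol | COc1c(Br)cc(Br)c(Br)c1O
A3 | alternative 1 | 2,4-dibromo-6-(trimethylsilyl)phenyl trifluoromethanesulfonate | C[Si](C)(C)c1cc(Br)cc(Br)c1OS(=O)(=O)C(F)(F)F
A4 | alternative 1 | 3,5-dibromobenzyne | BrC1=CC(Br)=CC#C1
A5 | alternative 2 | 2-bromo-6-(2,3,5-tribromo-6-methoxyphenoxy)phenol | COc1c(Br)cc(Br)c(Br)c1Oc1cccc(Br)c1O
A6 | alternative 2 | 2-(tert-butyldimethylsilyloxy)-3-(2,3,5-tribromo-6-methoxyphenoxy)cyclopenta-1,3-diene | COc1c(Br)cc(Br)c(Br)c1OC1=CCC=C1O[Si](C)(C)C(C)(C)C
A7 | alternative 2 | dibromocarbene | Br[C]Br
A8 | alternative 3 | 2-[2-(benzyloxy)-3,5-dibromophenoxy]-3,4,6-tribromophenol | Oc1c(Br)cc(Br)c(Br)c1Oc1cc(Br)cc(Br)c1OCc1ccccc1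
A9 | alternative 3 | 2-[2-(benzyloxy)-3,5-dibromophenoxy]-3-bromocyclohex-2-en-1-one | O=C1CCCC(Br)=C1Oc1cc(Br)cc(Br)c1OCc1ccccc1
A10 | alternative 3 | cyclohexane-1,3-dione | O=C1CCCC(=O)C1
A11 | alternative 3 | 2-[2-(benzyloxy)-3,5-dibromophenoxy]cyclohexane-1,3-dione | O=C1CCCC(=O)C1Oc1cc(Br)cc(Br)c1OCc1ccccc1
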